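**Atom and ring labels used throughout.** Oxolane: O1, C2 (carries ring A), C3 and C4 (methyl-bearing), C5 (carries ring B). Ring B: C1′ (bonded to C5), C3′ (side chain), C4′ (OH). Side chain: Cα (methine), Cβ (CH2), ring C at its end.

## The problem

The target is a 2,5-diaryl-3,4-dimethyloxolane. C2 carries ring A (4-hydroxyphenyl) and C5 carries ring B, a phenol with a CH(CH3)–CH2–aryl chain (Cα, Cβ, ring C) ortho to its hydroxyl. The ring is 2,3-trans, 3,4-cis, 4,5-trans (2S,3S,4R,5R), with both aryl groups on one face and both methyl groups on the other. With two equal aryl groups this core would be meso, so its handedness exists only because ring B differs from ring A. The two aryl groups must therefore be joined to the two enantiotopic ends of a meso dimethyl unit in a fixed order. Inside the ring each centre can be set from its neighbour, but Cα (R) lies beyond ring B, out of reach of the core, and needs reagent control of its own. The C2–O and C5–O bonds are each benzylic to a para-oxygenated ring, so they ionise under acid (epimerisation, ring opening) and can be hydrogenolysed. The three phenols are oxidation-prone and stay masked to the end. The enabling feature is the chain O(C4′)–C4′–C3′–Cα–Cβ. Joining that oxygen to Cβ gives a 2-aryl-3-methyl-2,3-dihydrobenzofuran, so ring C and Cβ can arrive as a benzyl-type ether on the ring B oxygen. Cα–Cβ is then made by carbenoid insertion into that ether's CH2 group, and the O–Cβ bond is cut again reductively.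

## Retrosynthesis

**Target 24 to dihydrobenzofuran 22.** No skeletal bond is cut. The ring B hydroxyl and one Cβ–H are traced back to the C2–O bond of a dihydrobenzofuran, and the other two phenols to benzyl ethers. Against separate deprotection and ring-opening steps, this places all reductive C–O cleavage in one operation, which passes through bisphenol 23. The precursor has all phenols masked and Cβ tied to the ring B oxygen. The forward step must cleave three benzylic aryl ether bonds and spare the two benzylic alkyl ether bonds of the oxolane.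

**22 to ester 19.** The C3 methyl of the dihydrobenzofuran is traced to a methoxycarbonyl group through tosylate 21 and alcohol 20. No bond of the skeleton changes. The ester is needed because it is the acceptor group of the carbenoid. The forward steps must avoid base at the ester stage, since C3 is both benzylic and α to the carbonyl.

**19 to diazo ester 18.** The C2–C3 bond of the dihydrobenzofuran (Cα–Cβ of the target) is cut. Cutting C3′–Cα instead would need an organometallic on the crowded ring B and a separate controller for Cα. Cutting Cβ–ring C would leave Cα to be set by alkylation. The chosen cut needs ring C and Cβ only as an ether. The precursor lacks one ring, one C–C bond and two stereocentres. The forward reaction must pick the ortho O–CH2 group over all other C–H bonds, close cis, and set C3 under catalyst control.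

**18 to arylacetate 17 to bromide 16.** The diazo group comes by diazo transfer. The C3′–CH2 bond is cut back to an aryl bromide and an acetate enolate equivalent. This keeps ring B free of carbonyl groups while the oxolane is built with organometallic reagents. The forward arylation must tolerate an ortho alkoxy group.

**16 to sulfone 10 and iodide 13.** The C5–C1′ bond is cut, giving an oxocarbenium electrophile (from 10) and an arylzinc nucleophile (15, made from 13 through 14). Iodide 13 is the ether of phenol 11 with benzyl chloride 12, so ring C and Cβ enter here in one step.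

- The neighbouring option was to add the aryl metal to the lactone and reduce the hemiketal. It is put aside because hydride would then choose the face and should enter anti to the two cis methyl groups, leaving ring B cis to them.
- The Lewis acid in that option would also endanger the 4-alkoxybenzyl ether.
- With the aryl group as the incoming species, the same facial preference gives the required 4,5-trans, 2,5-cis product.

**10 to lactol 9 to lactone 8 to keto acid 6.** These are functional-group changes at C5 (sulfone from lactol, lactol from lactone) and the C2–O bond (lactone from hydroxy acid 7, formed by ketone reduction). The lactone is chosen over an open-chain diol because it fixes C2 and differentiates the two ends. The reduction must give the carbinol anti to the adjacent methyl.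

**6 to meso anhydride 2 and bromide 3; 2 to 1.** The C2–ring A bond is cut. The two methyl centres are taken from a meso anhydride, obtained by hydrogenating 1, so only one enantiotopic choice has to be made. The chiral catalyst makes that choice as the arylzinc 5 (from 3 through 4) opens the anhydride. This replaces an auxiliary-based construction of two centres by one catalytic step.

## Roads not taken

**Alternative 1:** The cut is through C4–C5 and C2–C3 of the oxolane. In the forward sense SnCl4 ionises an acetal carbon that carries ring B. The oxocarbenium ion adds to a trisubstituted alkene (C4–C5), and the ring A benzylic carbon then shifts to the new cation (C2–C3). This contracts a six-membered oxacycle to the oxolane and leaves a formyl group on C3, giving A1.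

- Merits: one operation builds the ring, two C–C bonds and three ring centres. In ring construction it is clearly shorter than steps 2–7 here.
- Weak points for this target: C3 arrives quaternary, and the formyl group must be excised with retention (for example with stoichiometric RhCl(PPh3)3) at a neopentyl position.
- The phenols must be acylated to keep SnCl4 from ionising the benzylic C–O bonds, and the same deactivation lowers the migratory aptitude of the benzylic carbon.
- The methyl/formyl sense at C3 rests on a chair geometry that is hard to predict for the 3,4-cis series.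
- Cα must already be present on the ring B piece, so its control is left unsolved.
- The chosen plan sets against the shorter ring synthesis that each ring centre is fixed by a reaction of known sense, that no trace group has to be removed, and that its key step deals with Cα.

**Alternative 2:** The cut is at C3′–Cα and Cβ–ring C. The ring B aryllithium A2 adds to isopropenylboronic acid pinacol ester A3. Pd(OAc)2 with a MandyPhos ligand and the ring C triflate A4 then trigger 1,2-migration of ring B from boron to Cα as the aryl–palladium adds to the terminal carbon. This gives the tertiary boronic ester A5, and stereoretentive protodeboronation and debenzylation would finish the synthesis.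

- Merits: a convergent three-component union and a three-step endgame from a ring B bromide, against seven steps (8–14) here. In step count this road is better.
- Weak points: the migrating group carries an ortho benzyloxy substituent, so the boronate is congested.
- α-Substituted alkenyl boronates are the demanding substrate class for this coupling, in rate and in enantioselectivity.
- Lithium halide from the lithiation interferes with the coupling.
- The hindered tertiary benzylic boronate must then lose boron without erosion.
- It also needs an aryllithium on the finished core.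
- The chosen plan sets against the shorter endgame a catalyst system established on ortho-alkoxyaryl diazoacetates, a minor isomer that is a separable diastereomer at the ester stage, and no organolithium chemistry after the oxolane is closed.

**Alternative 3:** The cut is the C3–C4 bond. Hydrogen-atom transfer (Mn(dpm)3, PhSiH3, tert-butyl hydroperoxide) to one vinyl group of the bis-allylic ether A6 gives a secondary radical. It closes 5-exo onto the other vinyl group, and the primary radical is reduced, giving A7.

- Merits: the ring and both methyl-bearing centres form in one late step. The chair-like transition state of 5-exo closure predicts the required arrangement (1-substituent cis, 2- and 4-substituents trans). Either vinyl group may react first with the same result. It is shorter at the ring stage.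
- Weak points: A6 is an ether of two secondary benzylic allylic alcohols. Its two centres must be made separately and joined without ionisation or allylic transposition.
- Each C–H next to oxygen in A6 is benzylic and allylic, so hydrogen shift to the radical and alkene migration under the metal hydride compete.
- The cis preference between the new methyl groups is usually modest.
- Cα must again pre-exist.
- The chosen plan is longer in the ring synthesis but avoids a doubly activated ether and includes the control of Cα.

Key step: step 10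

Assumption: the senses of induction are taken as (S)-t-Bu-PHOX giving (2R,3S)-6 in step 2 and Rh2(S-PTTL)4 giving (2R,3S)-19 in step 10; should either run the other way, the mirror-image ligand or catalyst is used and nothing else changes.

## Route

Step 1
Reactants: 1 2,3-dimethylmaleic anhydride
Product: 2 (3R,4S)-3,4-dimethyloxolane-2,5-dione (meso cis-2,3-dimethylsuccinic anhydride)
Conditions: H2 (4 atm), 10% Pd/C, EtOAc, rt
Reagents that add atoms: none
Why: Heterogeneous catalytic hydrogenation adds both hydrogens to one face of the tetrasubstituted alkene, so the methyl groups end up cis and the product is the meso anhydride.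

Step 2
Reactants: 3 1-(benzyloxy)-4-bromobenzene; 2 (3R,4S)-3,4-dimethyloxolane-2,5-dione
Product: 6 (2R,3S)-4-[4-(benzyloxy)phenyl]-2,3-dimethyl-4-oxobutanoic acid, via aryllithium 4 (not isolated), via arylzinc triflate 5 (not isolated)
Conditions: 3, n-BuLi, THF, −78 °C; Zn(OTf)2, −78 °C → rt; then 2, [Rh(cod)Cl]2 (cat.), (S)-t-Bu-PHOX (cat.), THF, 50 °C; aq. HCl
Reagents that add atoms: none
Why: Rhodium-catalysed enantioselective desymmetrisation of a meso succinic anhydride with an arylzinc reagent: the chiral monovalent rhodium–phosphinooxazoline complex inserts into one of the two enantiotopic acyl–oxygen bonds and aryl transfer gives the keto acid. Both methyl centres come unchanged from 2; the catalyst only decides which carbonyl becomes the ketone.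

Step 3
Reactants: 6 (2R,3S)-4-[4-(benzyloxy)phenyl]-2,3-dimethyl-4-oxobutanoic acid
Product: 8 (3R,4S,5S)-5-[4-(benzyloxy)phenyl]-3,4-dimethyloxolan-2-one, via hydroxy acid 7 (not isolated)
Conditions: LiBH(s-Bu)3 (2.2 equiv), THF, −78 °C; then 2 M HCl, rt
Reagents that add atoms: none
Why: Felkin–Anh-controlled reduction of the α-methyl aryl ketone by the bulky hydride should give the carbinol anti to the adjacent methyl, and acidification lactonises with retention, placing the aryl group trans to that methyl. The same lactone is the thermodynamically preferred epimer at the benzylic carbon, so kinetic and thermodynamic control point the same way.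

Step 4
Reactants: 8 (3R,4S,5S)-5-[4-(benzyloxy)phenyl]-3,4-dimethyloxolan-2-one
Product: 9 (3R,4S,5S)-5-[4-(benzyloxy)phenyl]-3,4-dimethyloxolan-2-ol (mixture of C2 epimers)
Conditions: i-Bu2AlH (1.1 equiv), CH2Cl2, −78 °C; aq. potassium sodium tartrate
Reagents that add atoms: none
Why: Partial reduction of a lactone to the lactol; the tetrahedral aluminium hemiacetal is stable at low temperature, and the non-basic reagent leaves the α-methyl centre untouched.

Step 5
Reactants: 9 (3R,4S,5S)-5-[4-(benzyloxy)phenyl]-3,4-dimethyloxolan-2-ol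
Product: 10 (3R,4S,5S)-2-(benzenesulfonyl)-5-[4-(benzyloxy)phenyl]-3,4-dimethyloxolane (mixture of C2 epimers)
Conditions: PhSO2H, CaCl2, CH2Cl2, rt
Reagents that add atoms: benzenesulfinic acid, OS(=O)c1ccccc1
Why: Acid-mediated exchange of the anomeric hydroxyl for sulfinate (formation of a 2-sulfonyl cyclic ether); the configuration at the anomeric carbon is irrelevant because it is ionised in step 7.

Step 6
Reactants: 11 2-bromo-4-iodophenol; 12 4-(benzyloxy)benzyl chloride
Product: 13 1-{[4-(benzyloxy)phenyl]methoxy}-2-bromo-4-iodobenzene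
Conditions: K2CO3, Bu4NI (cat.), DMF, rt
Reagents that add atoms: none
Why: Williamson ether synthesis of a phenoxide with a reactive benzylic chloride; the ether is both the phenol protection and the carrier of Cβ and ring C.

Step 7
Reactants: 13 1-{[4-(benzyloxy)phenyl]methoxy}-2-bromo-4-iodobenzene; 10 (3R,4S,5S)-2-(benzenesulfonyl)-5-[4-(benzyloxy)phenyl]-3,4-dimethyloxolane
Product: 16 (2S,3S,4R,5R)-2-[4-(benzyloxy)phenyl]-5-(4-{[4-(benzyloxy)phenyl]methoxy}-3-bromophenyl)-3,4-dimethyloxolane, via arylmagnesium chloride 14 (not isolated), via arylzinc bromide 15 (not isolated)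
Conditions: 13, i-PrMgCl·LiCl, THF, −20 → 0 °C; ZnBr2, 0 °C → rt; then 10, THF, rt
Reagents that add atoms: none
Why: Substitution of a 2-sulfonyl cyclic ether by an arylzinc reagent: the zinc and magnesium halides assist loss of sulfinate to the oxolane oxocarbenium ion, and the aryl group should add to the face opposite the two cis methyl groups (inside attack on the envelope with the C3 methyl pseudo-equatorial), which places ring B trans to the C4 methyl and cis to ring A. Iodine–magnesium exchange is much faster than bromine–magnesium exchange, so the bromide survives for step 8.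

Step 8
Reactants: 16 (2S,3S,4R,5R)-2-[4-(benzyloxy)phenyl]-5-(4-{[4-(benzyloxy)phenyl]methoxy}-3-bromophenyl)-3,4-dimethyloxolane
Product: 17 methyl 2-{2-{[4-(benzyloxy)phenyl]methoxy}-5-[(2R,3R,4S,5S)-5-[4-(benzyloxy)phenyl]-3,4-dimethyloxolan-2-yl]phenyl}acetate
Conditions: BrZnCH2CO2Me (from BrCH2CO2Me and Zn, THF), Pd(dba)2 (cat.), Q-Phos (cat.), THF, 60 °C
Reagents that add atoms: bromo(2-methoxy-2-oxoethyl)zinc (Reformatsky reagent from methyl bromoacetate and zinc), COC(=O)C[Zn]Br
Why: Palladium-catalysed α-arylation of an ester as its zinc enolate (Negishi-type coupling of a Reformatsky reagent with an aryl bromide); the near-neutral conditions leave the benzylic ethers and the oxolane centres alone.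

Step 9
Reactants: 17 methyl 2-{2-{[4-(benzyloxy)phenyl]methoxy}-5-[(2R,3R,4S,5S)-5-[4-(benzyloxy)phenyl]-3,4-dimethyloxolan-2-yl]phenyl}acetate
Product: 18 methyl 2-{2-{[4-(benzyloxy)phenyl]methoxy}-5-[(2R,3R,4S,5S)-5-[4-(benzyloxy)phenyl]-3,4-dimethyloxolan-2-yl]phenyl}-2-diazoacetate
Conditions: p-ABSA, DBU, MeCN–THF, 0 °C → rt
Reagents that add atoms: 4-acetamidobenzenesulfonyl azide, CC(=O)Nc1ccc(S(=O)(=O)N=[N+]=[N-])cc1
Why: Regitz diazo transfer to an arylacetate, whose benzylic α-protons are acidic enough for DBU; the standard preparation of aryldiazoacetates.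

Step 10
Reactants: 18 methyl 2-{2-{[4-(benzyloxy)phenyl]methoxy}-5-[(2R,3R,4S,5S)-5-[4-(benzyloxy)phenyl]-3,4-dimethyloxolan-2-yl]phenyl}-2-diazoacetate
Product: 19 methyl (2R,3S)-2-[4-(benzyloxy)phenyl]-5-[(2R,3R,4S,5S)-5-[4-(benzyloxy)phenyl]-3,4-dimethyloxolan-2-yl]-2,3-dihydro-1-benzofuran-3-carboxylate (2-aryl and ester cis)
Conditions: Rh2(S-PTTL)4 (1–2 mol%), toluene, −60 °C
Reagents that add atoms: none
Why: The divalent rhodium carboxylate dimer, dirhodium tetrakis[N-phthaloyl-(S)-tert-leucinate], attacks the diazo carbon, nitrogen leaves, and the donor/acceptor rhodium carbenoid inserts into a C–H bond of the neighbouring O–CH2–aryl group through a concerted three-centre transition state with hydride-shift character, forming the C2–C3 bond (Cβ–Cα of the target) and releasing the catalyst. The closest known reaction type is the dirhodium carboxylate-catalysed enantioselective intramolecular C–H insertion of methyl 2-[2-(benzyloxy)phenyl]-2-diazoacetates to cis-2-aryl-2,3-dihydrobenzofuran-3-carboxylates, from which 18 differs only by para substituents. The one ring closes by 1,5-insertion: carbenoid carbon, two ring B carbons, the ether oxygen and the benzylic carbon form the five-membered ring. C3 is set by the chiral phthaloyl-tert-leucinate ligand shell, which decides the face of the carbenoid that meets the C–H bond; C2 follows from which enantiotopic benzylic hydrogen is taken, and the compact transition state places aryl and ester cis, so both centres are catalyst-controlled while the four oxolane centres, para to the reacting site, are spectators. The step needs site, cis and enantioselectivity: only the ortho ether CH2 can reach the carbenoid through a five-membered transition state, its C–H bonds are activated by the oxygen and by the electron-rich 4-(benzyloxy)phenyl group, and the low temperature with a stabilised carbenoid holds back dimerisation and arene addition. A minor isomer at C3 is a diastereomer of 19 and can be removed, and 19 is worked up without base so that the cis ester does not epimerise.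

Step 11
Reactants: 19 methyl (2R,3S)-2-[4-(benzyloxy)phenyl]-5-[(2R,3R,4S,5S)-5-[4-(benzyloxy)phenyl]-3,4-dimethyloxolan-2-yl]-2,3-dihydro-1-benzofuran-3-carboxylate
Product: 20 [(2R,3R)-2-[4-(benzyloxy)phenyl]-5-[(2R,3R,4S,5S)-5-[4-(benzyloxy)phenyl]-3,4-dimethyloxolan-2-yl]-2,3-dihydro-1-benzofuran-3-yl]methanol
Conditions: LiAlH4, THF, −40 → 0 °C
Reagents that add atoms: none
Why: Hydride reduction of the ester to the primary alcohol; at low temperature hydride addition to the carbonyl is much faster than deprotonation at C3, so the cis arrangement is kept (the descriptor at C3 changes only through priorities).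

Step 12
Reactants: 20 [(2R,3R)-2-[4-(benzyloxy)phenyl]-5-[(2R,3R,4S,5S)-5-[4-(benzyloxy)phenyl]-3,4-dimethyloxolan-2-yl]-2,3-dihydro-1-benzofuran-3-yl]methanol
Product: 21 [(2R,3R)-2-[4-(benzyloxy)phenyl]-5-[(2R,3R,4S,5S)-5-[4-(benzyloxy)phenyl]-3,4-dimethyloxolan-2-yl]-2,3-dihydro-1-benzofuran-3-yl]methyl 4-methylbenzenesulfonate
Conditions: TsCl, Et3N, DMAP (cat.), CH2Cl2, 0 °C → rt
Reagents that add atoms: 4-methylbenzenesulfonyl chloride, Cc1ccc(S(=O)(=O)Cl)cc1
Why: Sulfonylation of a primary alcohol; no stereocentre is involved.

Step 13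
Reactants: 21 [(2R,3R)-2-[4-(benzyloxy)phenyl]-5-[(2R,3R,4S,5S)-5-[4-(benzyloxy)phenyl]-3,4-dimethyloxolan-2-yl]-2,3-dihydro-1-benzofuran-3-yl]methyl 4-methylbenzenesulfonate
Product: 22 (2R,3S)-2-[4-(benzyloxy)phenyl]-5-[(2R,3R,4S,5S)-5-[4-(benzyloxy)phenyl]-3,4-dimethyloxolan-2-yl]-3-methyl-2,3-dihydro-1-benzofuran
Conditions: LiEt3BH, THF, 0 → 50 °C
Reagents that add atoms: none
Why: SN2 displacement of a primary tosylate by the strongly nucleophilic, weakly basic triethylborohydride, which copes with β-branched tosylates and should outrun elimination toward the benzylic C3–H.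

Step 14
Reactants: 22 (2R,3S)-2-[4-(benzyloxy)phenyl]-5-[(2R,3R,4S,5S)-5-[4-(benzyloxy)phenyl]-3,4-dimethyloxolan-2-yl]-3-methyl-2,3-dihydro-1-benzofuran
Product: 24 2-[(2R)-1-(4-hydroxyphenyl)propan-2-yl]-4-[(2R,3R,4S,5S)-5-(4-hydroxyphenyl)-3,4-dimethyloxolan-2-yl]phenol (CNP0232576.1), via dihydrobenzofuran bisphenol 23 (not isolated)
Conditions: H2 (1 atm), 10% Pd/C, EtOAc–EtOH, rt
Reagents that add atoms: none
Why: Catalytic hydrogenolysis of benzylic C–O bonds: the two unhindered benzyl aryl ethers should go first (to 23), then the benzylic C2–O bond of the dihydrobenzofuran, which is also a benzylic aryl ether and releases a phenol and ring strain. The oxolane C–O bonds are benzylic alkyl ethers with a poor leaving group and are expected to survive under neutral conditions, as they do when related 2,5-diaryloxolanes are debenzylated. Cα is not touched, so the (3S) centre of 22 becomes the (R) methine of 24.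

## Compound list

1 | 2,3-dimethylmaleic anhydride | CC1=C(C)C(=O)OC1=O | starting material
2 | (3R,4S)-3,4-dimethyloxolane-2,5-dione (meso) | C[C@@H]1[C@H](C)C(=O)OC1=O | intermediate
3 | 1-(benzyloxy)-4-bromobenzene | Brc1ccc(OCc2ccccc2)cc1 | starting material
4 | [4-(benzyloxy)phenyl]lithium | [Li]c1ccc(OCc2ccccc2)cc1 | intermediate
5 | [4-(benzyloxy)phenyl]zinc trifluoromethanesulfonate | O=S(=O)(O[Zn]c1ccc(OCc2ccccc2)cc1)C(F)(F)F | intermediate
6 | (2R,3S)-4-[4-(benzyloxy)phenyl]-2,3-dimethyl-4-oxobutanoic acid | C[C@@H](C(=O)O)[C@H](C)C(=O)c1ccc(OCc2ccccc2)cc1 | intermediate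
7 | (2R,3S,4S)-4-[4-(benzyloxy)phenyl]-4-hydroxy-2,3-dimethylbutanoic acid | C[C@@H](C(=O)O)[C@H](C)[C@@H](c1ccc(OCc2ccccc2)cc1)O | intermediate
8 | (3R,4S,5S)-5-[4-(benzyloxy)phenyl]-3,4-dimethyloxolan-2-one | C[C@@H]1[C@H](C)[C@@H](c2ccc(OCc3ccccc3)cc2)OC1=O | intermediate
9 | (3R,4S,5S)-5-[4-(benzyloxy)phenyl]-3,4-dimethyloxolan-2-ol (C2 epimers) | C[C@@H]1[C@H](C)[C@@H](c2ccc(OCc3ccccc3)cc2)OC1O | intermediate
10 | (3R,4S,5S)-2-(benzenesulfonyl)-5-[4-(benzyloxy)phenyl]-3,4-dimethyloxolane (C2 epimers) | C[C@@H]1[C@H](C)[C@@H](c2ccc(OCc3ccccc3)cc2)OC1S(=O)(=O)c1ccccc1 | intermediate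
11 | 2-bromo-4-iodophenol | Oc1ccc(I)cc1Br | starting material
12 | 4-(benzyloxy)benzyl chloride | ClCc1ccc(OCc2ccccc2)cc1 | starting material
13 | 1-{[4-(benzyloxy)phenyl]methoxy}-2-bromo-4-iodobenzene | Brc1cc(I)ccc1OCc1ccc(OCc2ccccc2)cc1 | intermediate
14 | (4-{[4-(benzyloxy)phenyl]methoxy}-3-bromophenyl)magnesium chloride | Cl[Mg]c1ccc(OCc2ccc(OCc3ccccc3)cc2)c(Br)c1 | intermediate
15 | (4-{[4-(benzyloxy)phenyl]methoxy}-3-bromophenyl)zinc bromide | Br[Zn]c1ccc(OCc2ccc(OCc3ccccc3)cc2)c(Br)c1 | intermediate
16 | (2S,3S,4R,5R)-2-[4-(benzyloxy)phenyl]-5-(4-{[4-(benzyloxy)phenyl]methoxy}-3-bromophenyl)-3,4-dimethyloxolane | C[C@@H]1[C@H](C)[C@@H](c2ccc(OCc3ccccc3)cc2)O[C@H]1c1ccc(OCc2ccc(OCc3ccccc3)cc2)c(Br)c1 | intermediate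
17 | methyl 2-{2-{[4-(benzyloxy)phenyl]methoxy}-5-[(2R,3R,4S,5S)-5-[4-(benzyloxy)phenyl]-3,4-dimethyloxolan-2-yl]phenyl}acetate | C[C@@H]1[C@H](C)[C@@H](c2ccc(OCc3ccccc3)cc2)O[C@H]1c1ccc(OCc2ccc(OCc3ccccc3)cc2)c(CC(=O)OC)c1 | intermediate
18 | methyl 2-{2-{[4-(benzyloxy)phenyl]methoxy}-5-[(2R,3R,4S,5S)-5-[4-(benzyloxy)phenyl]-3,4-dimethyloxolan-2-yl]phenyl}-2-diazoacetate | C[C@@H]1[C@H](C)[C@@H](c2ccc(OCc3ccccc3)cc2)O[C@H]1c1ccc(OCc2ccc(OCc3ccccc3)cc2)c(C(=[N+]=[N-])C(=O)OC)c1 | intermediate
19 | methyl (2R,3S)-2-[4-(benzyloxy)phenyl]-5-[(2R,3R,4S,5S)-5-[4-(benzyloxy)phenyl]-3,4-dimethyloxolan-2-yl]-2,3-dihydro-1-benzofuran-3-carboxylate | C[C@@H]1[C@H](C)[C@@H](c2ccc(OCc3ccccc3)cc2)O[C@H]1c1ccc2O[C@@H](c3ccc(OCc4ccccc4)cc3)[C@@H](C(=O)OC)c2c1 | intermediate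
20 | [(2R,3R)-2-[4-(benzyloxy)phenyl]-5-[(2R,3R,4S,5S)-5-[4-(benzyloxy)phenyl]-3,4-dimethyloxolan-2-yl]-2,3-dihydro-1-benzofuran-3-yl]methanol | C[C@@H]1[C@H](C)[C@@H](c2ccc(OCc3ccccc3)cc2)O[C@H]1c1ccc2O[C@@H](c3ccc(OCc4ccccc4)cc3)[C@@H](CO)c2c1 | intermediate
21 | [(2R,3R)-2-[4-(benzyloxy)phenyl]-5-[(2R,3R,4S,5S)-5-[4-(benzyloxy)phenyl]-3,4-dimethyloxolan-2-yl]-2,3-dihydro-1-benzofuran-3-yl]methyl 4-methylbenzenesulfonate | C[C@@H]1[C@H](C)[C@@H](c2ccc(OCc3ccccc3)cc2)O[C@H]1c1ccc2O[C@@H](c3ccc(OCc4ccccc4)cc3)[C@@H](COS(=O)(=O)c3ccc(C)cc3)c2c1 | intermediate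
22 | (2R,3S)-2-[4-(benzyloxy)phenyl]-5-[(2R,3R,4S,5S)-5-[4-(benzyloxy)phenyl]-3,4-dimethyloxolan-2-yl]-3-methyl-2,3-dihydro-1-benzofuran | C[C@@H]1[C@H](C)[C@@H](c2ccc(OCc3ccccc3)cc2)O[C@H]1c1ccc2O[C@@H](c3ccc(OCc4ccccc4)cc3)[C@@H](C)c2c1 | intermediate
23 | 4-[(2R,3S)-5-[(2R,3R,4S,5S)-5-(4-hydroxyphenyl)-3,4-dimethyloxolan-2-yl]-3-methyl-2,3-dihydro-1-benzofuran-2-yl]phenol | C[C@@H]1[C@H](C)[C@@H](c2ccc(O)cc2)O[C@H]1c1ccc2O[C@@H](c3ccc(O)cc3)[C@@H](C)c2c1 | intermediate
24 | 2-[(2R)-1-(4-hydroxyphenyl)propan-2-yl]-4-[(2R,3R,4S,5S)-5-(4-hydroxyphenyl)-3,4-dimethyloxolan-2-yl]phenol (CNP0232576.1) | C[C@@H]1[C@H](C)[C@@H](c2ccc(O)cc2)O[C@H]1c1ccc(O)c([C@H](C)Cc2ccc(O)cc2)c1 | target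

## Step count and risk

Total: 14 steps. Longest linear sequence: 13 steps (steps 1–5 and 7–14, from 1); step 6 is a one-step branch.

**Step 10 (key step).** The catalyst may discriminate the carbenoid faces less well on this large substrate. Carbenoid dimerisation or addition to the electron-rich ring C may compete at the low temperature needed. The cis ester may epimerise during isolation. The fallback gives up the carbenoid and sets Cα by dynamic kinetic resolution; it sets out from 16 and rejoins the route at 24.
- Palladium-catalysed α-arylation of commercial 1-[4-(benzyloxy)phenyl]propan-1-one with 16 (Pd2(dba)3, XPhos, NaOt-Bu, toluene, 80 °C) would give the α-aryl ketone 1-[4-(benzyloxy)phenyl]-2-{2-{[4-(benzyloxy)phenyl]methoxy}-5-[(2R,3R,4S,5S)-5-[4-(benzyloxy)phenyl]-3,4-dimethyloxolan-2-yl]phenyl}propan-1-one F1, a mixture of readily interconverting epimers at the methine.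
- Hydrogenation with RuCl2[(S)-xylbinap][(S)-daipen] or its mirror image (t-BuOK, i-PrOH, H2) reduces one epimer while base keeps the methine equilibrating. It would give the (2S)-configured alcohol 1-[4-(benzyloxy)phenyl]-2-{2-{[4-(benzyloxy)phenyl]methoxy}-5-[(2R,3R,4S,5S)-5-[4-(benzyloxy)phenyl]-3,4-dimethyloxolan-2-yl]phenyl}propan-1-ol F2. Its methine has the spatial arrangement of Cα in 24.
- Hydrogenolysis over Pd/C then removes the benzylic hydroxyl and all benzyl-type ethers to give 24.

**Step 14.** C–O hydrogenolysis may be unselective: the oxolane benzylic C–O bonds may begin to cleave before the more hindered dihydrobenzofuran C2–O bond has opened, or the opening may stall. The fallback sets out from bisphenol 23, isolated by stopping the hydrogenolysis once the two benzyl ethers are gone, and rejoins at 24.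
- In aqueous-ethanolic NaOH with excess NaBH4 at 40–50 °C the ring C phenoxide should expel the ring B phenoxide to give the quinone methide 4-[(2R)-2-{2-hydroxy-5-[(2R,3R,4S,5S)-5-(4-hydroxyphenyl)-3,4-dimethyloxolan-2-yl]phenyl}propylidene]cyclohexa-2,5-dien-1-one F3.
- Borohydride reduces F3 at the exocyclic carbon to the CH2 group of 24 before it can tautomerise.
- The corresponding opening at ring A would expel an alkoxide and should not compete.

**Step 7.** Facial selectivity at C5 may be poor, the hindered functionalised aryl group may transfer sluggishly, or the ring A benzylic carbon may ionise under the Lewis acidic salts. The fallback closes the ring by etherification and sets out from 8 and 13, rejoining at 16.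
- Iodine–lithium exchange on 13 (n-BuLi, THF, −78 °C) gives (4-{[4-(benzyloxy)phenyl]methoxy}-3-bromophenyl)lithium F4.
- F4 adds once to 8 to give the hemiketal (3R,4S,5S)-5-[4-(benzyloxy)phenyl]-2-(4-{[4-(benzyloxy)phenyl]methoxy}-3-bromophenyl)-3,4-dimethyloxolan-2-ol F5.
- LiAlH4 (THF, −78 → 0 °C) reduces the open keto form under Felkin–Anh control to (1S,2S,3R,4R)-1-[4-(benzyloxy)phenyl]-4-(4-{[4-(benzyloxy)phenyl]methoxy}-3-bromophenyl)-2,3-dimethylbutane-1,4-diol F6.
- MsCl and Et3N (CH2Cl2, 0 °C) activate one benzylic hydroxyl, and the other closes the ring through the stabilised benzylic cation with each aryl group trans to its neighbouring methyl, giving 16.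

**Step 2.** The catalyst may not fully discriminate the enantiotopic carbonyl groups, or the centre α to the new ketone may epimerise. The fallback separates desymmetrisation from C–C bond formation; it sets out from 2 and rejoins at 8.
- Cinchona alkaloid-mediated methanolysis (quinine or quinidine, whichever gives the required sense, MeOH, toluene, −55 °C) gives (2S,3R)-4-methoxy-2,3-dimethyl-4-oxobutanoic acid F7.
- (COCl)2 with catalytic DMF gives methyl (2R,3S)-4-chloro-2,3-dimethyl-4-oxobutanoate F8.
- Pd(PPh3)4-catalysed Negishi acylation of arylzinc 5 gives methyl (2R,3S)-4-[4-(benzyloxy)phenyl]-2,3-dimethyl-4-oxobutanoate F9.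
- Reduction with LiBH(s-Bu)3 (THF, −78 °C → rt) and closure of the alkoxide onto the methyl ester give 8.

## Further compounds

F1 | step 10 | 1-[4-(benzyloxy)phenyl]-2-{2-{[4-(benzyloxy)phenyl]methoxy}-5-[(2R,3R,4S,5S)-5-[4-(benzyloxy)phenyl]-3,4-dimethyloxolan-2-yl]phenyl}propan-1-one (epimers at C2 of the propanone) | C[C@@H]1[C@H](C)[C@@H](c2ccc(OCc3ccccc3)cc2)O[C@H]1c1ccc(OCc2ccc(OCc3ccccc3)cc2)c(C(C)C(=O)c2ccc(OCc3ccccc3)cc2)c1
F2 | step 10 | (2S)-1-[4-(benzyloxy)phenyl]-2-{2-{[4-(benzyloxy)phenyl]methoxy}-5-[(2R,3R,4S,5S)-5-[4-(benzyloxy)phenyl]-3,4-dimethyloxolan-2-yl]phenyl}propan-1-ol (carbinol centre left undefined, it is removed next) | C[C@@H]1[C@H](C)[C@@H](c2ccc(OCc3ccccc3)cc2)O[C@H]1c1ccc(OCc2ccc(OCc3ccccc3)cc2)c([C@H](C)C(O)c2ccc(OCc3ccccc3)cc2)c1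
F3 | step 14 | 4-[(2R)-2-{2-hydroxy-5-[(2R,3R,4S,5S)-5-(4-hydroxyphenyl)-3,4-dimethyloxolan-2-yl]phenyl}propylidene]cyclohexa-2,5-dien-1-one | C[C@@H]1[C@H](C)[C@@H](c2ccc(O)cc2)O[C@H]1c1ccc(O)c([C@H](C)C=C2C=CC(=O)C=C2)c1
F4 | step 7 | (4-{[4-(benzyloxy)phenyl]methoxy}-3-bromophenyl)lithium | [Li]c1ccc(OCc2ccc(OCc3ccccc3)cc2)c(Br)c1
F5 | step 7 | (3R,4S,5S)-5-[4-(benzyloxy)phenyl]-2-(4-{[4-(benzyloxy)phenyl]methoxy}-3-bromophenyl)-3,4-dimethyloxolan-2-ol (C2 epimers) | C[C@@H]1[C@H](C)[C@@H](c2ccc(OCc3ccccc3)cc2)OC1(O)c1ccc(OCc2ccc(OCc3ccccc3)cc2)c(Br)c1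
F6 | step 7 | (1S,2S,3R,4R)-1-[4-(benzyloxy)phenyl]-4-(4-{[4-(benzyloxy)phenyl]methoxy}-3-bromophenyl)-2,3-dimethylbutane-1,4-diol | C[C@@H]([C@@H](O)c1ccc(OCc2ccc(OCc3ccccc3)cc2)c(Br)c1)[C@H](C)[C@@H](c1ccc(OCc2ccccc2)cc1)O
F7 | step 2 | (2S,3R)-4-methoxy-2,3-dimethyl-4-oxobutanoic acid | C[C@@H](C(=O)OC)[C@H](C)C(=O)O
F8 | step 2 | methyl (2R,3S)-4-chloro-2,3-dimethyl-4-oxobutanoate | C[C@@H](C(=O)OC)[C@H](C)C(=O)Cl
F9 | step 2 | methyl (2R,3S)-4-[4-(benzyloxy)phenyl]-2,3-dimethyl-4-oxobutanoate | C[C@@H](C(=O)OC)[C@H](C)C(=O)c1ccc(OCc2ccccc2)cc1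
A1 | alternative 1 | tris-pivalate of the target carrying a formyl group at oxolane C3 in place of hydrogen | C[C@@H]1[C@](C=O)(C)[C@@H](c2ccc(OC(=O)C(C)(C)C)cc2)O[C@H]1c1ccc(OC(=O)C(C)(C)C)c([C@H](C)Cc2ccc(OC(=O)C(C)(C)C)cc2)c1
A2 | alternative 2 | ring B aryllithium of the bis-O-benzyl diaryloxolane (lithium at C3′) | C[C@@H]1[C@H](C)[C@@H](c2ccc(OCc3ccccc3)cc2)O[C@H]1c1ccc(OCc2ccccc2)c([Li])c1
A3 | alternative 2 | isopropenylboronic acid pinacol ester | C=C(C)B1OC(C)(C)C(C)(C)O1
A4 | alternative 2 | 4-(benzyloxy)phenyl trifluoromethanesulfonate | O=S(=O)(Oc1ccc(OCc2ccccc2)cc1)C(F)(F)F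
A5 | alternative 2 | tertiary benzylic pinacol boronate of the tris-O-benzyl target (boron on Cα) | C[C@@H]1[C@H](C)[C@@H](c2ccc(OCc3ccccc3)cc2)O[C@H]1c1ccc(OCc2ccccc2)c([C@](B2OC(C)(C)C(C)(C)O2)(C)Cc2ccc(OCc3ccccc3)cc2)c1
A6 | alternative 3 | bis-allylic diaryl ether with both carbinol centres configured as C2 and C5 of the target | C=C[C@@H](c1ccc(OCc2ccccc2)cc1)O[C@H](C=C)c1ccc(OCc2ccccc2)c([C@H](C)Cc2ccc(OCc3ccccc3)cc2)c1
A7 | alternative 3 | tris-O-benzyl ether of the target | C[C@@H]1[C@H](C)[C@@H](c2ccc(OCc3ccccc3)cc2)O[C@H]1c1ccc(OCc2ccccc2)c([C@H](C)Cc2ccc(OCc3ccccc3)cc2)c1
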